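The route rests on closing ring B (O, C9, C10, C11, C12; chain numbered C1–C15 from the alkyne end) by bromoetherification of an E-C12=C13 alkene: the oxygen on C9 attacks C12 while bromine adds anti at C13. The key step exploits the cis C9–C10 fusion of ring B with ring A (O, C7–C10). Its precursor holds ring A as a γ-lactone with O8 and O9 tied in an isopropylidene ketal (all-cis, L-lyxono pattern); the ketal oxygen is the nucleophile, so one operation forms ring B, sets C12 and C13, installs bromine and leaves O8 protected. The lactone is later opened to an alkynol and reclosed as the E-enol ether; C8–Br comes last.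

Key step: step 6

Remark on the chemistry: O8, O9 and O10 are the oxygens on C8, C9 and C10; MOP = 2-methoxyprop-2-yl. Compounds 1, 6, 18 and 23 are assumed to be commercial. The target is (2E,3S,3aR,5R,6aS)-3-bromo-5-[(1S)-1-bromopropyl]-2-[(3Z)-hex-3-en-5-yn-1-ylidene]hexahydrofuro[3,2-b]furan.

Step 1
Reactants: 1 2,3-O-isopropylidene-D-ribono-1,4-lactone
Product: 2 2,3-O-isopropylidene-5-O-methanesulfonyl-D-ribono-1,4-lactone
Conditions: MsCl, pyridine, CH2Cl2, 0 °C to rt
Reagents that add atoms: methanesulfonyl chloride, CS(=O)(=O)Cl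
Why: O-Sulfonylation of the only free hydroxyl (primary, sugar C5) turns it into a leaving group without touching a stereocenter.

Step 2
Reactants: 2 2,3-O-isopropylidene-5-O-methanesulfonyl-D-ribono-1,4-lactone
Product: 4 2,3-O-isopropylidene-L-lyxono-1,4-lactone, via potassium 4,5-anhydro-2,3-O-isopropylidene-D-ribonate 3 (not isolated)
Conditions: KOH, H2O, rt; then aq. HCl to pH 2
Reagents that add atoms: potassium hydroxide, [K+].[OH-]
Why: Saponification frees the sugar C4 alkoxide, which displaces the mesylate (intramolecular Williamson epoxide closure), and on acidification the carboxyl group reopens the epoxide at C4 by 5-exo SN2 lactonisation, so this center (the later C10) is inverted to the all-cis L-lyxo arrangement.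

Step 3
Reactants: 4 2,3-O-isopropylidene-L-lyxono-1,4-lactone
Product: 5 2,3-O-isopropylidene-5-O-(trifluoromethanesulfonyl)-L-lyxono-1,4-lactone
Conditions: Tf2O, pyridine, CH2Cl2, −20 °C
Reagents that add atoms: trifluoromethanesulfonic anhydride, O=S(=O)(OS(=O)(=O)C(F)(F)F)C(F)(F)F
Why: Triflation of the primary alcohol gives an electrophile reactive enough for cuprate substitution at low temperature.

Step 4
Reactants: 6 but-1-yne
Product: 8 (E)-1-iodobut-1-ene, via (E)-but-1-enylzirconocene chloride 7 (not isolated)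
Conditions: Cp2Zr(H)Cl, THF, 0 °C to rt; then I2, 0 °C
Reagents that add atoms: iodine, [I][I]
Why: Hydrozirconation is a syn, terminal-selective addition of Zr–H, and iodinolysis of the C–Zr bond goes with retention, which fixes the E geometry.

Step 5
Reactants: 5 2,3-O-isopropylidene-5-O-(trifluoromethanesulfonyl)-L-lyxono-1,4-lactone; 8 (E)-1-iodobut-1-ene
Product: 11 (3aR,6S,6aR)-2,2-dimethyl-6-[(2E)-pent-2-en-1-yl]dihydrofuro[3,4-d][1,3]dioxol-4(3aH)-one, via (E)-but-1-enyllithium 9 (not isolated), via lithium bis[(E)-but-1-enyl]cuprate 10 (not isolated)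
Conditions: 8 (3 equiv), t-BuLi (6 equiv), Et2O, −78 °C; CuI (1.5 equiv), −40 °C; then 5, THF, −78 to −30 °C; aq. NH4Cl
Reagents that add atoms: none
Why: SN2 substitution of the primary triflate by a Gilman alkenylcuprate forms the C11–C12 bond with retention of the E geometry, and the weakly basic cuprate should leave the lactone and its α-center alone at low temperature.

Step 6
Reactants: 11 (3aR,6S,6aR)-2,2-dimethyl-6-[(2E)-pent-2-en-1-yl]dihydrofuro[3,4-d][1,3]dioxol-4(3aH)-one
Product: 14 (3R,3aR,5R,6aS)-5-[(1S)-1-bromopropyl]-3-[(2-methoxypropan-2-yl)oxy]tetrahydrofuro[3,2-b]furan-2(3H)-one, via tricyclic oxonium ion 12 (not isolated), via O8 oxocarbenium ion 13 (not isolated)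
Conditions: NBS (1.2 equiv), MeOH (5 equiv), NaHCO3, MeCN, −30 to 0 °C
Reagents that add atoms: N-bromosuccinimide, O=C1CCC(=O)N1Br; methanol, CO
Why: NBS converts the E-alkene reversibly into a bromonium ion, and the ketal oxygen on C9 opens it at C12, anti to bromine, in a 5-exo-trig closure of ring B to give the tricyclic oxonium ion 12; this ion ejects its ketal carbon as the oxocarbenium ion 13 on O8, which methanol traps as the MOP ether. The closest known reaction type is the halonium-induced cyclisation of ene acetals and n-pentenyl acetals with participation of an acetal oxygen in the presence of an alcohol. C13 is set by the stereospecific anti addition of oxygen and bromine across the E double bond. C12 is set by the substrate: in 12 the lactone, the dioxolane and the new oxolane all share C9 and form a bowl (possible only because O8, O9 and C11 are all cis), so C13 should sit on the convex face, cis to H9 and H10, as in the target. The step needs site selectivity for O9 over O8 (5-exo against a bridged 6-exo closure), facial selectivity (the bowl) and intramolecular capture ahead of methanol (only a few equivalents of methanol, low temperature).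

Step 7
Reactants: 14 (3R,3aR,5R,6aS)-5-[(1S)-1-bromopropyl]-3-[(2-methoxypropan-2-yl)oxy]tetrahydrofuro[3,2-b]furan-2(3H)-one
Product: 15 (3R,3aR,5R,6aS)-5-[(1S)-1-bromopropyl]-3-[(2-methoxypropan-2-yl)oxy]hexahydrofuro[3,2-b]furan-2-ol (mixture of anomers)
Conditions: i-Bu2AlH, CH2Cl2, −78 °C; aq. potassium sodium tartrate
Reagents that add atoms: none
Why: Partial reduction of a lactone by i-Bu2AlH stops at the tetrahedral aluminate at −78 °C and gives the lactol on work-up, while the base-stable MOP ketal and the secondary bromide are not touched.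

Step 8
Reactants: 15 (3R,3aR,5R,6aS)-5-[(1S)-1-bromopropyl]-3-[(2-methoxypropan-2-yl)oxy]hexahydrofuro[3,2-b]furan-2-ol
Product: 17 (2R,3S,5R)-5-[(1S)-1-bromopropyl]-2-[(1S)-1-hydroxyprop-2-yn-1-yl]oxolan-3-ol, via MOP-protected alkynol 16 (not isolated)
Conditions: dimethyl (1-diazo-2-oxopropyl)phosphonate, K2CO3, MeOH, 0 °C to rt; aqueous work-up; then PPTS (cat.), MeOH, rt
Reagents that add atoms: dimethyl (1-diazo-2-oxopropyl)phosphonate, CC(=O)C(=[N+]=[N-])P(=O)(OC)OC
Why: Seyferth–Gilbert homologation with the Ohira–Bestmann reagent converts the open hydroxy-aldehyde form of the lactol into the terminal alkyne (C6 added, ring A opened, O10 freed) without change at C8, and mild acid then removes the MOP ketal by transketalisation to methanol.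

Step 9
Reactants: 17 (2R,3S,5R)-5-[(1S)-1-bromopropyl]-2-[(1S)-1-hydroxyprop-2-yn-1-yl]oxolan-3-ol; 18 (Z)-1,3-dichloropropene
Product: 19 (2R,3S,5R)-5-[(1S)-1-bromopropyl]-2-[(1S,5Z)-6-chloro-1-hydroxyhex-5-en-2-yn-1-yl]oxolan-3-ol
Conditions: CuI (20 mol %), K2CO3, Bu4NCl, DMF, rt
Reagents that add atoms: none
Why: Copper-catalysed SN2 coupling of a terminal alkyne with an allylic chloride (Jeffery-type conditions) forms the C5–C6 bond at the allylic CH2 only and keeps the Z vinyl chloride, the free hydroxyls and the bromide.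

Step 10
Reactants: 19 (2R,3S,5R)-5-[(1S)-1-bromopropyl]-2-[(1S,5Z)-6-chloro-1-hydroxyhex-5-en-2-yn-1-yl]oxolan-3-ol
Product: 21 (2R,3S,5R)-5-[(1S)-1-bromopropyl]-2-[(1R,2E,5Z)-6-chloro-1-hydroxy-2-iodohexa-2,5-dien-1-yl]oxolan-3-ol, via C7 vinylstannane 20 (not isolated)
Conditions: PdCl2(PPh3)2 (3 mol %), Bu3SnH (slow addition), THF, 0 °C; then I2, CH2Cl2, 0 °C
Reagents that add atoms: iodine, [I][I]
Why: Palladium-catalysed hydrostannation is a syn addition in which the propargylic carbinol steers tin to the proximal alkyne carbon C7, and iododestannylation with retention then gives the vinyl iodide with iodine trans to C5.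

Step 11
Reactants: 21 (2R,3S,5R)-5-[(1S)-1-bromopropyl]-2-[(1R,2E,5Z)-6-chloro-1-hydroxy-2-iodohexa-2,5-dien-1-yl]oxolan-3-ol
Product: 22 (2E,3R,3aS,5R,6aS)-5-[(1S)-1-bromopropyl]-2-[(3Z)-4-chlorobut-3-en-1-ylidene]hexahydrofuro[3,2-b]furan-3-ol
Conditions: CuI (10 mol %), 1,10-phenanthroline (20 mol %), Cs2CO3, toluene, 80 °C
Reagents that add atoms: none
Why: Copper-catalysed intramolecular O-vinylation (Ullmann-type C–O coupling) of the C10 hydroxyl with the vinyl iodide closes ring A in a 5-exo mode with retention of the alkene geometry, so the ring oxygen ends trans to C5 (the E enol ether).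

Step 12
Reactants: 22 (2E,3R,3aS,5R,6aS)-5-[(1S)-1-bromopropyl]-2-[(3Z)-4-chlorobut-3-en-1-ylidene]hexahydrofuro[3,2-b]furan-3-ol; 23 ethynyltrimethylsilane
Product: 24 (2E,3R,3aS,5R,6aS)-5-[(1S)-1-bromopropyl]-2-[(3Z)-6-(trimethylsilyl)hex-3-en-5-yn-1-ylidene]hexahydrofuro[3,2-b]furan-3-ol
Conditions: PdCl2(PhCN)2 (5 mol %), CuI (10 mol %), piperidine, rt
Reagents that add atoms: none
Why: Sonogashira coupling of a Z vinyl chloride under Linstrumelle-type conditions proceeds with retention of the Z geometry and should tolerate the enol ether, the free alcohol and the unactivated secondary bromide.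

Step 13
Reactants: 24 (2E,3R,3aS,5R,6aS)-5-[(1S)-1-bromopropyl]-2-[(3Z)-6-(trimethylsilyl)hex-3-en-5-yn-1-ylidene]hexahydrofuro[3,2-b]furan-3-ol
Product: 25 (2E,3R,3aS,5R,6aS)-5-[(1S)-1-bromopropyl]-2-[(3Z)-hex-3-en-5-yn-1-ylidene]hexahydrofuro[3,2-b]furan-3-ol
Conditions: K2CO3 (cat.), MeOH, 0 °C
Reagents that add atoms: none
Why: Base-catalysed methanolysis of the alkynyl C–Si bond (protodesilylation) frees the terminal alkyne and leaves the base-stable enol ether intact.

Step 14
Reactants: 25 (2E,3R,3aS,5R,6aS)-5-[(1S)-1-bromopropyl]-2-[(3Z)-hex-3-en-5-yn-1-ylidene]hexahydrofuro[3,2-b]furan-3-ol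
Product: 26 (2E,3S,3aR,5R,6aS)-3-bromo-5-[(1S)-1-bromopropyl]-2-[(3Z)-hex-3-en-5-yn-1-ylidene]hexahydrofuro[3,2-b]furan
Conditions: CBr4, PPh3, 2,6-lutidine, CH2Cl2, −20 to 0 °C
Reagents that add atoms: carbon tetrabromide, BrC(Br)(Br)Br
Why: Appel bromination, in which the concave-face C8 alkoxyphosphonium group is displaced by bromide from the convex face in an SN2 reaction with inversion, placing bromine trans to the C9 oxygen as in the target while lutidine shields the enol ether from acid.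

Compound list
1 | 2,3-O-isopropylidene-D-ribono-1,4-lactone, (3aR,6R,6aR)-6-(hydroxymethyl)-2,2-dimethyldihydrofuro[3,4-d][1,3]dioxol-4(3aH)-one | O=C1O[C@H](CO)[C@H]2OC(C)(C)O[C@@H]12 | starting material
2 | 2,3-O-isopropylidene-5-O-methanesulfonyl-D-ribono-1,4-lactone | O=C1O[C@H](COS(C)(=O)=O)[C@H]2OC(C)(C)O[C@@H]12 | intermediate
3 | potassium 4,5-anhydro-2,3-O-isopropylidene-D-ribonate (carboxylate on the dioxolane, 4R epoxide) | [K+].[O-]C(=O)[C@@H]1OC(C)(C)O[C@@H]1[C@H]1CO1 | intermediate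
4 | 2,3-O-isopropylidene-L-lyxono-1,4-lactone, (3aR,6S,6aR)-6-(hydroxymethyl)-2,2-dimethyldihydrofuro[3,4-d][1,3]dioxol-4(3aH)-one | O=C1O[C@@H](CO)[C@H]2OC(C)(C)O[C@@H]12 | intermediate
5 | 2,3-O-isopropylidene-5-O-(trifluoromethanesulfonyl)-L-lyxono-1,4-lactone | O=C1O[C@@H](COS(=O)(=O)C(F)(F)F)[C@H]2OC(C)(C)O[C@@H]12 | intermediate
6 | but-1-yne | CCC#C | starting material
7 | chlorobis(cyclopentadienyl)[(E)-but-1-enyl]zirconium | CC/C=C/[Zr+2]Cl.c1cc[cH-]c1.c1cc[cH-]c1 | intermediate
8 | (E)-1-iodobut-1-ene | CC/C=C/I | intermediate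
9 | (E)-but-1-enyllithium | [Li]/C=C/CC | intermediate
10 | lithium bis[(E)-but-1-enyl]cuprate | [Li+].CC/C=C/[Cu-]/C=C/CC | intermediate
11 | (3aR,6S,6aR)-2,2-dimethyl-6-[(2E)-pent-2-en-1-yl]dihydrofuro[3,4-d][1,3]dioxol-4(3aH)-one (5-C-butenyl-5-deoxy-L-lyxonolactone acetonide; O8, O9 and the pentenyl chain all cis) | O=C1O[C@@H](C/C=C/CC)[C@H]2OC(C)(C)O[C@@H]12 | intermediate
12 | tricyclic oxonium ion: the ketal oxygen on C9 also bonded to C12, so that lactone, dioxolane and new oxolane share C9; C13 bromide exo; succinimide anion as counter-ion | O=C1O[C@H]2C[C@H]([C@@H](Br)CC)[O+]3[C@H]2[C@H]1OC3(C)C.O=C1CCC(=O)[N-]1 | intermediate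
13 | oxocarbenium ion: the bicyclic bromolactone of 14 carrying a propan-2-ylideneoxonium group on O8; succinimide anion as counter-ion | O=C1O[C@H]2C[C@H]([C@@H](Br)CC)O[C@H]2[C@H]1[O+]=C(C)C.O=C1CCC(=O)[N-]1 | intermediate
14 | (3R,3aR,5R,6aS)-5-[(1S)-1-bromopropyl]-3-[(2-methoxypropan-2-yl)oxy]tetrahydrofuro[3,2-b]furan-2(3H)-one | O=C1O[C@H]2C[C@H]([C@@H](Br)CC)O[C@H]2[C@H]1OC(C)(C)OC | intermediate
15 | (3R,3aR,5R,6aS)-5-[(1S)-1-bromopropyl]-3-[(2-methoxypropan-2-yl)oxy]hexahydrofuro[3,2-b]furan-2-ol, both anomers | OC1O[C@H]2C[C@H]([C@@H](Br)CC)O[C@H]2[C@H]1OC(C)(C)OC | intermediate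
16 | (2R,3S,5R)-5-[(1S)-1-bromopropyl]-2-{(1S)-1-[(2-methoxypropan-2-yl)oxy]prop-2-yn-1-yl}oxolan-3-ol | C#C[C@H](OC(C)(C)OC)[C@@H]1O[C@@H]([C@@H](Br)CC)C[C@@H]1O | intermediate
17 | (2R,3S,5R)-5-[(1S)-1-bromopropyl]-2-[(1S)-1-hydroxyprop-2-yn-1-yl]oxolan-3-ol | C#C[C@H](O)[C@@H]1O[C@@H]([C@@H](Br)CC)C[C@@H]1O | intermediate
18 | (Z)-1,3-dichloropropene | Cl/C=C\CCl | starting material
19 | (2R,3S,5R)-5-[(1S)-1-bromopropyl]-2-[(1S,5Z)-6-chloro-1-hydroxyhex-5-en-2-yn-1-yl]oxolan-3-ol | Cl/C=C\CC#C[C@H](O)[C@@H]1O[C@@H]([C@@H](Br)CC)C[C@@H]1O | intermediate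
20 | (2R,3S,5R)-5-[(1S)-1-bromopropyl]-2-[(1R,2E,5Z)-6-chloro-1-hydroxy-2-(tributylstannyl)hexa-2,5-dien-1-yl]oxolan-3-ol | Cl/C=C\C/C=C(/[Sn](CCCC)(CCCC)CCCC)[C@H](O)[C@@H]1O[C@@H]([C@@H](Br)CC)C[C@@H]1O | intermediate
21 | (2R,3S,5R)-5-[(1S)-1-bromopropyl]-2-[(1R,2E,5Z)-6-chloro-1-hydroxy-2-iodohexa-2,5-dien-1-yl]oxolan-3-ol | Cl/C=C\C/C=C(/I)[C@H](O)[C@@H]1O[C@@H]([C@@H](Br)CC)C[C@@H]1O | intermediate
22 | (2E,3R,3aS,5R,6aS)-5-[(1S)-1-bromopropyl]-2-[(3Z)-4-chlorobut-3-en-1-ylidene]hexahydrofuro[3,2-b]furan-3-ol | Cl/C=C\C/C=C1/O[C@H]2C[C@H]([C@@H](Br)CC)O[C@H]2[C@H]1O | intermediate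
23 | ethynyltrimethylsilane | C#C[Si](C)(C)C | starting material
24 | (2E,3R,3aS,5R,6aS)-5-[(1S)-1-bromopropyl]-2-[(3Z)-6-(trimethylsilyl)hex-3-en-5-yn-1-ylidene]hexahydrofuro[3,2-b]furan-3-ol | C[Si](C)(C)C#C/C=C\C/C=C1/O[C@H]2C[C@H]([C@@H](Br)CC)O[C@H]2[C@H]1O | intermediate
25 | (2E,3R,3aS,5R,6aS)-5-[(1S)-1-bromopropyl]-2-[(3Z)-hex-3-en-5-yn-1-ylidene]hexahydrofuro[3,2-b]furan-3-ol | C#C/C=C\C/C=C1/O[C@H]2C[C@H]([C@@H](Br)CC)O[C@H]2[C@H]1O | intermediate
26 | (2E,3S,3aR,5R,6aS)-3-bromo-5-[(1S)-1-bromopropyl]-2-[(3Z)-hex-3-en-5-yn-1-ylidene]hexahydrofuro[3,2-b]furan | C#C/C=C\C/C=C1/O[C@H]2C[C@H]([C@@H](Br)CC)O[C@H]2[C@@H]1Br | target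

Total step count: 14. Longest linear sequence: 13 steps (steps 1–3 and 5–14, from 1 to 26); step 4 is a one-step side branch.

Steps most likely to fail

1. Step 6. Methanol may capture the bromonium ion before the ketal oxygen does, the oxonium ion may collapse by a path other than loss of the ketal carbon, or O8 may compete with O9. The fallback sets out from 11 and comes back at 14. Hydrolysis of the ketal with CF3CO2H/H2O at 0 °C should give (3R,4S,5S)-3,4-dihydroxy-5-[(2E)-pent-2-en-1-yl]oxolan-2-one F1. NBS in MeCN at 0 °C should then effect a conventional hydroxyl bromoetherification, O9 closing 5-exo on the convex face of the cis-fused bicycle, to give (3R,3aS,5R,6aS)-5-[(1S)-1-bromopropyl]-3-hydroxytetrahydrofuro[3,2-b]furan-2(3H)-one F2. Ketalisation of the C8 hydroxyl with 2-methoxypropene and catalytic PPTS in CH2Cl2 returns 14.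

2. Step 10. Tin may add to the distal alkyne carbon C6, and the tin hydride may reduce the C13–Br bond by a radical chain. The fallback sets out from 19 and comes back at 22, skipping 20 and 21: direct syn hydroalkoxylation with La[N(SiMe3)2]3 (cat.) in toluene at 60 °C. Insertion of the alkyne into the La–O10 bond is syn and 5-exo, and protonolysis of the La–C6 bond should give the E enol ether. This fallback makes no new compound (F0).

3. Step 14. Bromide may attack C6 with allylic transposition, the oxyphosphonium ion may ionise, and traces of HBr may add to the enol ether. The fallback sets out from 25 and comes back at 26 and separates activation from displacement. Chloromethanesulfonyl chloride and 2,6-lutidine in CH2Cl2 at −20 °C should give (2E,3R,3aR,5R,6aS)-5-[(1S)-1-bromopropyl]-2-[(3Z)-hex-3-en-5-yn-1-ylidene]hexahydrofuro[3,2-b]furan-3-yl chloromethanesulfonate F3. LiBr in THF at 0 °C should then displace the sulfonate from the convex face with inversion to give 26.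

Further compounds
F1 | step 6 | (3R,4S,5S)-3,4-dihydroxy-5-[(2E)-pent-2-en-1-yl]oxolan-2-one | O=C1O[C@@H](C/C=C/CC)[C@@H](O)[C@H]1O
F2 | step 6 | (3R,3aS,5R,6aS)-5-[(1S)-1-bromopropyl]-3-hydroxytetrahydrofuro[3,2-b]furan-2(3H)-one | O=C1O[C@H]2C[C@H]([C@@H](Br)CC)O[C@H]2[C@H]1O
F0 | step 10 | none | none
F3 | step 14 | (2E,3R,3aR,5R,6aS)-5-[(1S)-1-bromopropyl]-2-[(3Z)-hex-3-en-5-yn-1-ylidene]hexahydrofuro[3,2-b]furan-3-yl chloromethanesulfonate | C#C/C=C\C/C=C1/O[C@H]2C[C@H]([C@@H](Br)CC)O[C@H]2[C@H]1OS(=O)(=O)CCl
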